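**Retrosynthetic overview** (ring numbered as a furan-2(5H)-one: O1, C2 lactone carbonyl, C3 methyl, C4 carboxyl, C5 stereocentre)
- Target 11 comes from 10, its 4-methoxybenzyl ester with the side-chain ketone as a dioxolane, by one acid treatment.
- Key disconnection: the ring O1–C5 bond and the C4–CO2R bond are cut together, giving the acyclic (aS)-2-methyl-2,3-allenoic acid 9, CO and 4-methoxybenzyl alcohol (three components); the only ring of the target is formed in this step.
- Enabling feature: the tetrasubstituted C3=C4 alkene, carrying the methyl and the carboxyl and lying between carbonyl C2 and the oxygenated stereocentre C5, is a latent allene. Ring atoms C2–C5 are C1–C4 of a 2,3-allenoic acid whose own carboxyl oxygen lies beside the allene terminus, and ring C4 is the central allene carbon that becomes the vinyl–palladium carbon on ring closure.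
- 9 comes from the (R)-propargylic mesylate 8 by stereospecific hydroxycarbonylation (so both carbonyl carbons on the ring come from CO); 8 comes from ynone 6 by Noyori transfer hydrogenation and mesylation.
- 6 comes from Weinreb amide 5 and a propynyl Grignard reagent; the chain comes from methyl 11-bromoundecanoate 1 and ketal chloride 2 by Cu-catalysed alkyl–alkyl coupling.

Key step: step 7

Remark: the side-chain ketone is carried as its ethylene ketal from step 1 to step 8; the required stereochemical sense, (R)-carbinol → (aS)-allene → (S)-lactone, follows from two successive anti events and was derived from the geometry of the allene.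

**Step 1**
Reactants: 1 methyl 11-bromoundecanoate; 2 2-(3-chloropropyl)-2-methyl-1,3-dioxolane
Product: 4 methyl 14-(2-methyl-1,3-dioxolan-2-yl)tetradecanoate, via the Grignard reagent 3 (not isolated)
Conditions: 2, Mg turnings, THF, 50 °C; then added to 1, Li2CuCl4 (3 mol %), THF/NMP, −20 → 0 °C
Reagents that add atoms: none
Why: Kochi-type Cu-catalysed alkyl–alkyl cross-coupling, in which the primary alkyl Grignard reagent 3 should displace the primary bromide of 1 at low temperature much faster than it adds to the methyl ester, while the dioxolane is inert to both Grignard formation and coupling.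

**Step 2**
Reactants: 4 methyl 14-(2-methyl-1,3-dioxolan-2-yl)tetradecanoate
Product: 5 N-methoxy-N-methyl-14-(2-methyl-1,3-dioxolan-2-yl)tetradecanamide
Conditions: MeNH(OMe)·HCl (1.5 equiv), i-PrMgCl (3.0 equiv), THF, −20 → 0 °C
Reagents that add atoms: N,O-dimethylhydroxylamine hydrochloride, CNOC.Cl
Why: Weinreb amide formation by direct aminolysis of the methyl ester with the chloromagnesium amide of N,O-dimethylhydroxylamine, generated in the flask by i-PrMgCl, which at this temperature acts only as a base and leaves the ketal untouched.

**Step 3**
Reactants: 5 N-methoxy-N-methyl-14-(2-methyl-1,3-dioxolan-2-yl)tetradecanamide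
Product: 6 17-(2-methyl-1,3-dioxolan-2-yl)heptadec-2-yn-4-one
Conditions: CH3C≡CMgBr (1.5 equiv), THF, 0 °C → rt; inverse quench into cold aq. NH4Cl
Reagents that add atoms: 1-propynylmagnesium bromide, CC#C[Mg]Br
Why: Weinreb ketone synthesis, in which the alkynyl Grignard reagent adds once to give a magnesium-chelated tetrahedral intermediate that collapses to the ynone only on quench, so no tertiary alcohol should form.

**Step 4**
Reactants: 6 17-(2-methyl-1,3-dioxolan-2-yl)heptadec-2-yn-4-one
Product: 7 (R)-17-(2-methyl-1,3-dioxolan-2-yl)heptadec-2-yn-4-ol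
Conditions: RuCl[(R,R)-TsDPEN](p-cymene) (1 mol %), KOH (1 mol %), i-PrOH, rt
Reagents that add atoms: none
Why: Noyori asymmetric transfer hydrogenation of an alkyl alkynyl ketone, in which the conjugated C≡C bond takes the place of the aryl group in the catalyst–substrate contact so that the (R,R)-catalyst should give the (R)-carbinol under catalyst control, while the alkyne and the ketal are not reduced.

**Step 5**
Reactants: 7 (R)-17-(2-methyl-1,3-dioxolan-2-yl)heptadec-2-yn-4-ol
Product: 8 (R)-17-(2-methyl-1,3-dioxolan-2-yl)heptadec-2-yn-4-yl methanesulfonate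
Conditions: MsCl (1.3 equiv), Et3N (1.5 equiv), CH2Cl2, −40 °C; cold aqueous work-up, used without chromatography
Reagents that add atoms: methanesulfonyl chloride, CS(=O)(=O)Cl
Why: O-sulfonylation (mesylation) of the secondary alcohol takes place at oxygen only, so the configuration of the carbinol carbon is retained and the hydroxyl becomes a leaving group for the next step.

**Step 6**
Reactants: 8 (R)-17-(2-methyl-1,3-dioxolan-2-yl)heptadec-2-yn-4-yl methanesulfonate
Product: 9 (aS)-2-methyl-17-(2-methyl-1,3-dioxolan-2-yl)heptadeca-2,3-dienoic acid
Conditions: Pd(PPh3)4 (5 mol %), CO (1 atm), 2,6-lutidine (1.2 equiv), THF/H2O, rt; work-up at pH 4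
Reagents that add atoms: carbon monoxide, [C-]#[O+]; water, O
Why: Tsuji-type hydroxycarbonylation of a propargylic electrophile, in which zerovalent palladium should displace the mesylate in an anti SN2' sense to give an allenylpalladium species, CO inserts with retention and water cleaves the acylpalladium, so the (R)-centre is transferred to the (aS)-axis while 2,6-lutidine takes up the methanesulfonic acid and protects the ketal.

**Step 7**
Reactants: 9 (aS)-2-methyl-17-(2-methyl-1,3-dioxolan-2-yl)heptadeca-2,3-dienoic acid
Product: 10 4-methoxybenzyl (S)-4-methyl-2-[13-(2-methyl-1,3-dioxolan-2-yl)tridecyl]-5-oxo-2,5-dihydrofuran-3-carboxylate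
Conditions: Pd(OAc)2 (5 mol %), p-benzoquinone (1.5 equiv), CO (1 atm), 4-MeOC6H4CH2OH (5 equiv), THF, rt
Reagents that add atoms: carbon monoxide, [C-]#[O+]; 4-methoxybenzyl alcohol, COc1ccc(CO)cc1
Why: Proposed new method: Pd(OAc)2 should bind the distal C3=C4 π-bond of 9 on the lobe turned away from the carboxyl, the carboxylate oxygen then adds to the allene terminus C4 (the future ring C5) in an anti oxypalladation that closes the O1–C5 bond and leaves a 5-oxo-2,5-dihydrofuran-3-yl–palladium species at the former central allene carbon, CO inserts into this vinyl–palladium bond, 4-methoxybenzyl alcohol cleaves the acylpalladium to the ester, and p-benzoquinone returns zerovalent palladium to divalent palladium. The closest known reaction types are the divalent-palladium-catalysed cyclisation of 2,3-allenoic acids in which the same furanonyl–palladium intermediate is captured by allylic halides, and the oxidative cyclisation–alkoxycarbonylation of allenyl alcohols, amines and ketones under CO; capture of the allenoic-acid-derived vinylpalladium by CO and an alcohol is the element not yet shown. The furanone ring closes in a 5-endo mode, the oxygen attacking the sp2 terminus of the allene. The C5 stereocentre is set by axial-to-central chirality transfer: the carboxyl lies in the plane of the C3=C4 π-lobes and can reach only one face of C4, so the (aS)-axis should be converted into the (S)-centre whichever face the metal occupies. The step needs 5-endo attack at C4 (attack at the central carbon would give a strained four-membered lactone), CO insertion faster than protodepalladation or oxidative dimerisation, and no racemisation of the allene before ring closure. These are secured by the C2 carboxyl held beside C4, by the CO atmosphere with an excess of the alcohol, and by a halide-free and phosphine-free catalyst with acetate as the only base, and the ketal is a spectator.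

**Step 8**
Reactants: 10 4-methoxybenzyl (S)-4-methyl-2-[13-(2-methyl-1,3-dioxolan-2-yl)tridecyl]-5-oxo-2,5-dihydrofuran-3-carboxylate
Product: 11 (S)-4-methyl-5-oxo-2-(14-oxopentadecyl)-2,5-dihydrofuran-3-carboxylic acid
Conditions: TFA/CH2Cl2/H2O (10:10:1), anisole (5 equiv), 0 °C → rt
Reagents that add atoms: water, O
Why: Acidolysis of the 4-methoxybenzyl ester (ionisation to the benzylic cation, which anisole traps by Friedel–Crafts alkylation) and acid-catalysed hydrolysis of the dioxolane should occur in one pot, and because no base is present the C5–H of the butenolide is not removed and the stereocentre should be kept.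

**Compound list**
1 | methyl 11-bromoundecanoate | COC(=O)CCCCCCCCCCBr | starting material
2 | 2-(3-chloropropyl)-2-methyl-1,3-dioxolane | CC1(CCCCl)OCCO1 | starting material
3 | [3-(2-methyl-1,3-dioxolan-2-yl)propyl]magnesium chloride | CC1(CCC[Mg]Cl)OCCO1 | intermediate (not isolated)
4 | methyl 14-(2-methyl-1,3-dioxolan-2-yl)tetradecanoate | COC(=O)CCCCCCCCCCCCCC1(C)OCCO1 | intermediate
5 | N-methoxy-N-methyl-14-(2-methyl-1,3-dioxolan-2-yl)tetradecanamide | CON(C)C(=O)CCCCCCCCCCCCCC1(C)OCCO1 | intermediate
6 | 17-(2-methyl-1,3-dioxolan-2-yl)heptadec-2-yn-4-one | CC#CC(=O)CCCCCCCCCCCCCC1(C)OCCO1 | intermediate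
7 | (R)-17-(2-methyl-1,3-dioxolan-2-yl)heptadec-2-yn-4-ol | CC#C[C@H](O)CCCCCCCCCCCCCC1(C)OCCO1 | intermediate
8 | (R)-17-(2-methyl-1,3-dioxolan-2-yl)heptadec-2-yn-4-yl methanesulfonate | CC#C[C@H](OS(C)(=O)=O)CCCCCCCCCCCCCC1(C)OCCO1 | intermediate
9 | (aS)-2-methyl-17-(2-methyl-1,3-dioxolan-2-yl)heptadeca-2,3-dienoic acid | [H]C(CCCCCCCCCCCCCC1(C)OCCO1)=[C@]=C(C)C(=O)O | intermediate
10 | 4-methoxybenzyl (S)-4-methyl-2-[13-(2-methyl-1,3-dioxolan-2-yl)tridecyl]-5-oxo-2,5-dihydrofuran-3-carboxylate | CC1(OCCO1)CCCCCCCCCCCCC[C@@H]2OC(=O)C(C)=C2C(=O)OCc3ccc(OC)cc3 | intermediate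
11 | (S)-4-methyl-5-oxo-2-(14-oxopentadecyl)-2,5-dihydrofuran-3-carboxylic acid | CC(=O)CCCCCCCCCCCCC[C@@H]1OC(=O)C(C)=C1C(=O)O | target

**Step count**
Total steps: 8. Longest linear sequence: 8 steps (1 → 11).

**Steps most likely to fail**

Step 7 (proposed new method). The furanonyl–palladium intermediate may be protonated before CO inserts (plain cycloisomerisation), may dimerise oxidatively, or the allene axis may racemise on the metal before ring closure; oxidant may also be used up by carbonylation of the alcohol. The fallback uses known chemistry, closes the same O1–C5 bond and runs from 9 back to 10. Iodolactonisation of 9 with N-iodosuccinimide (CH2Cl2, 0 °C) should deliver, by the same geometrically enforced attack of the carboxylate on C4, (S)-4-iodo-3-methyl-5-[13-(2-methyl-1,3-dioxolan-2-yl)tridecyl]furan-2(5H)-one F1. Alkoxycarbonylation of this vinyl iodide (PdCl2(PPh3)2 cat., CO 1 atm, 4-methoxybenzyl alcohol, i-Pr2NEt, DMF, 50 °C) should then give 10.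

Step 6. Enantiopurity may erode through equilibration of the allenylpalladium intermediate or racemisation of the product by zerovalent palladium, and the mesylate may solvolyse in the aqueous medium. The fallback replaces palladium carbonylation by an organocopper anti SN2' substitution; regioselective attack at the ester-bearing alkyne carbon rests on analogy with γ-mesyloxy enoates. It runs from 5 back to 9.
- Reduction of 5 with i-Bu2AlH (THF, −78 °C) should give 14-(2-methyl-1,3-dioxolan-2-yl)tetradecanal F2.
- Addition of ethyl propiolate mediated by Me2Zn and the ProPhenol ligand enantiomer that leads to the (S)-carbinol should give ethyl (S)-4-hydroxy-17-(2-methyl-1,3-dioxolan-2-yl)heptadec-2-ynoate F3.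
- Mesylation (MsCl, Et3N, CH2Cl2, −40 °C) should give ethyl (S)-4-(methanesulfonyloxy)-17-(2-methyl-1,3-dioxolan-2-yl)heptadec-2-ynoate F4.
- MeMgBr with CuBr·SMe2 and LiBr (THF, −78 °C) should deliver methyl to the ester-bearing alkyne carbon anti to the mesylate, giving ethyl (aS)-2-methyl-17-(2-methyl-1,3-dioxolan-2-yl)heptadeca-2,3-dienoate F5. Because methyl, not the carboxyl, enters anti here, the (S)-carbinol is the one required.
- Saponification (LiOH, THF/H2O, 0 °C) should give 9.

Step 1. Grignard formation from the alkyl chloride may stall, Wurtz-type homocoupling may compete, and the Grignard reagent may add to the methyl ester. The fallback reverses the polarity so that the ester sits on a tolerant organozinc; it starts from 2 and 1 and returns at 4. Finkelstein exchange on 2 (NaI, NaHCO3, acetone, reflux) should give 2-(3-iodopropyl)-2-methyl-1,3-dioxolane F6. Zinc insertion into 1 (Zn dust, LiCl, THF, 50 °C) should give (11-methoxy-11-oxoundecyl)zinc bromide F7. A nickel-catalysed alkyl–alkyl Negishi coupling of F7 with F6 (Ni(cod)2, s-Bu-pybox, DMA, rt) should give 4.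

**Further compounds**
F1 | step 7 | (S)-4-iodo-3-methyl-5-[13-(2-methyl-1,3-dioxolan-2-yl)tridecyl]furan-2(5H)-one | CC1(OCCO1)CCCCCCCCCCCCC[C@@H]2OC(=O)C(C)=C2I
F2 | step 6 | 14-(2-methyl-1,3-dioxolan-2-yl)tetradecanal | O=CCCCCCCCCCCCCCC1(C)OCCO1
F3 | step 6 | ethyl (S)-4-hydroxy-17-(2-methyl-1,3-dioxolan-2-yl)heptadec-2-ynoate | CCOC(=O)C#C[C@@H](O)CCCCCCCCCCCCCC1(C)OCCO1
F4 | step 6 | ethyl (S)-4-(methanesulfonyloxy)-17-(2-methyl-1,3-dioxolan-2-yl)heptadec-2-ynoate | CCOC(=O)C#C[C@@H](OS(C)(=O)=O)CCCCCCCCCCCCCC1(C)OCCO1
F5 | step 6 | ethyl (aS)-2-methyl-17-(2-methyl-1,3-dioxolan-2-yl)heptadeca-2,3-dienoate | [H]C(CCCCCCCCCCCCCC1(C)OCCO1)=[C@]=C(C)C(=O)OCC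
F6 | step 1 | 2-(3-iodopropyl)-2-methyl-1,3-dioxolane | CC1(CCCI)OCCO1
F7 | step 1 | (11-methoxy-11-oxoundecyl)zinc bromide | COC(=O)CCCCCCCCCC[Zn]Br
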